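A small charge of reagent shows what each unit of it is worth, so I begin with the two earlier runs, where reagent is the limiting reagent.

| setting | grey | violet | beta | epsilon |
|---|---|---|---|---|
| substrate | 0.10 M | 0.10 M | 0.10 M | 0.10 M |
| reagent | 0.50 equiv | 0.75 equiv | 1.00 equiv | 1.00 equiv |
| remark | run made earlier | run made earlier |  |  |
| time |  |  | 20 min | 80 min |

| run | time / min | mono adduct / % |
|---|---|---|
| grey | 15.0 | 45.7 |
| grey | 30.0 | 48.8 |
| grey | 50.0 | 47.7 |
| grey | 60.0 | 48.5 |
| grey | 80.0 | 47.9 |
| violet | 8.00 | 64.3 |
| violet | 20.0 | 68.2 |
| violet | 40.0 | 70.6 |
| violet | 60.0 | 72.1 |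
| violet | 80.0 | 72.0 |

(readings scatter by 1 percentage point)



- which one finishes higher in amount of mono adduct, in percent of the substrate charged ("neither" within 2 percentage points) (beta / epsilon / neither)
- amount of mono adduct at the end, in percent of the substrate charged, beta
- amount of mono adduct at the end, in percent of the substrate charged, epsilon

I divide the last mono adduct reading by the equivalents charged, once for each flask:

grey: 95.8 %
violet: 96.0 %

This yield per equivalent comes out alike from two different flasks, within the scatter of a reading, so I trust it as a reading and take 96.0 % as the ceiling at 1.00 equiv.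

The small thing is the correction below that ceiling. Let κ be the rate constant times the starting [substrate], y the reading as a fraction and P the plateau of that run. With unequal charges, one step gives

κ = ln[(1 − y)P/(P − y)] / [(1 − P)t]

grey, 15.0 min: 0.316 min⁻¹
violet, 8.00 min: 0.538 min⁻¹
violet, 20.0 min: 0.321 min⁻¹

Here the ways part. The early violet reading stands apart, while the two later readings, from different flasks, agree. The one-step law gives no single κ across these readings, and the tail is what I need, so I set the early value aside and keep 0.321 min⁻¹. With equal charges, the fraction unreacted is 1/(1 + κt), so my own reckoning is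

beta: 83.1 %
epsilon: 92.4 %

The forecast also chooses epsilon, with 86 % for beta and 93 % for epsilon, both higher than mine, on the ground that “the tail is slow because both run out together”.

The flask gives 80.5 % for beta and 91.3 % for epsilon, so epsilon finishes higher.

    substrate + reagent → mono adduct (k = 0.110 M⁻¹ s⁻¹)
    reagent + mono adduct ⇌ double product (K = 17.0 M⁻¹, k = 0.0130 M⁻¹ s⁻¹)
    mono adduct → over-reaction product (k = 1.90 × 10⁻⁶ s⁻¹)

In beta at 20.0 min, the double product holds 7.73 % of the substrate charged; at 200 min it holds 1.33 %, and mono adduct stands at 94.6 %. For a neighbour of beta charged with 0.250 equiv of reagent, the yield per equivalent gives 24.0 %, and that flask holds 24.5 % mono adduct at 20.0 min.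

The data come from a simulation with constants of no real substance.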